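**Retrosynthetic overview**

- The route rests on ring A (O1, C2 bearing the guaiacyl group, C3 bearing CH2OH, C4 bearing the carbinol arm, C5). It divides into an O1–C5–C4 three-atom unit with a vinyl group on C4 as one-carbon handle, and a C2–C3 two-carbon unit that is an arylidene malonate.
- Target ⇐ hydrogenolysis and desilylation ⇐ (R)-carbinol by hydride reduction of the C4 aryl ketone ⇐ aryl Grignard addition to the C4 aldehyde ⇐ oxidative cleavage of the C4 vinyl group.
- All-trans ring A ⇐ loss of one ester from C3 with equilibration ⇐ cis-2-aryl-4-vinyloxolane-3,3-diester.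
- Ring A (the only ring formed) ⇐ palladium-catalysed asymmetric [3+2] annulation of racemic 2-vinyloxirane with the Knoevenagel product of O-benzylvanillin and dimethyl malonate.

Key step: step 2

Numbering remark: in all names ring A is O1, C2 (aryl carbon), C3, C4, C5, and C7' is the carbinol carbon on C4. Descriptor changes at C2 (5 to 7) and C3 (7 to 8) are priority changes, not inversions.

Assumption: the (S,S) antipode of the DACH-phenyl bisphosphine is taken to give the (2R,4S) cycloadduct; if the first run shows the opposite sense, the (R,R) ligand is used with no other change.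

**Step 1**
Reactants: 1 O-benzylvanillin [4-(benzyloxy)-3-methoxybenzaldehyde]; 2 dimethyl malonate
Product: 3 dimethyl 2-[4-(benzyloxy)-3-methoxybenzylidene]malonate
Conditions: piperidine (0.1 equiv), AcOH (0.1 equiv), toluene, reflux, Dean–Stark
Reagents that add atoms: none
Why: Knoevenagel condensation of the malonate with a non-enolisable aryl aldehyde, driven to the arylidene malonate by azeotropic removal of water; no stereocentre is formed.

**Step 2**
Reactants: 3 dimethyl 2-[4-(benzyloxy)-3-methoxybenzylidene]malonate; 4 racemic 2-vinyloxirane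
Product: 5 dimethyl (2R,4S)-2-[4-(benzyloxy)-3-methoxyphenyl]-4-vinyloxolane-3,3-dicarboxylate (aryl and vinyl cis)
Conditions: Pd2(dba)3·CHCl3 (2.5 mol %), (S,S)-DACH-phenyl bisphosphine [N,N'-(1S,2S)-cyclohexane-1,2-diylbis(2-diphenylphosphinobenzamide)] (7.5 mol %), 4 (2 equiv, added slowly), THF, rt
Reagents that add atoms: none
Why: Zerovalent palladium ionises the allylic C–O bond of 4 to a zwitterionic π-allyl palladium alkoxide (divalent palladium); the alkoxide adds reversibly to the benzylic carbon of 3 (O1–C2) and the malonate anion so formed alkylates the allyl unit (C3–C4), which is the pattern of the known palladium-catalysed [3+2] cycloadditions of vinyl oxiranes with doubly activated alkenes. Ring A closes in the 5-exo mode, C3 attacking the internal allyl carbon anti to palladium, since attack at the allyl terminus would require a seven-membered ring. C4 is set by the ligand: the diastereomeric π-allyl complexes from the two enantiomers of 4 interconvert by π–σ–π isomerisation at the unsubstituted terminus faster than they cyclise, so the process is a dynamic kinetic asymmetric transformation. C2 is set relative to C4 in the same ring closure: because the oxa-Michael addition is reversible, both C2 epimers of the open adduct are available and the one closing through an envelope with aryl and allyl both pseudo-equatorial, the 2,4-cis one, is drained. The step needs enantioselectivity and 2,4-cis diastereoselectivity; the irreversible closure to a quaternary C3 fixes both centres and offsets the modest electrophilicity of the electron-rich acceptor, and any 2,4-trans isomer is removed by chromatography.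

**Step 3**
Reactants: 5 dimethyl (2R,4S)-2-[4-(benzyloxy)-3-methoxyphenyl]-4-vinyloxolane-3,3-dicarboxylate
Product: 7 methyl (2S,3S,4S)-2-[4-(benzyloxy)-3-methoxyphenyl]-4-vinyloxolane-3-carboxylate (all-trans), via C3-epimeric monoester mixture 6 (not isolated)
Conditions: LiCl (3 equiv), H2O (2 equiv), DMSO, 150 °C; then NaOMe (0.5 equiv), MeOH, 50 °C
Reagents that add atoms: none
Why: Krapcho dealkoxycarbonylation (chloride SN2 attack on an ester methyl group, loss of CO2, protonation of the ester enolate) leaves one ester on C3, and methoxide then equilibrates C3 through the enolate to the ester trans to both the C2 aryl and the C4 vinyl group, the only isomer without a cis-vicinal interaction, while C2 and C4 are untouched.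

**Step 4**
Reactants: 7 methyl (2S,3S,4S)-2-[4-(benzyloxy)-3-methoxyphenyl]-4-vinyloxolane-3-carboxylate
Product: 8 [(2S,3R,4S)-2-[4-(benzyloxy)-3-methoxyphenyl]-4-vinyloxolan-3-yl]methanol
Conditions: LiAlH4, THF, 0 °C
Reagents that add atoms: none
Why: Hydride reduction of the ester with LiAlH4 gives the primary alcohol without touching the vinyl group or the benzyl ether, and C3 is no longer epimerisable afterwards.

**Step 5**
Reactants: 8 [(2S,3R,4S)-2-[4-(benzyloxy)-3-methoxyphenyl]-4-vinyloxolan-3-yl]methanol
Product: 9 tert-butyl{[(2S,3R,4S)-2-[4-(benzyloxy)-3-methoxyphenyl]-4-vinyloxolan-3-yl]methoxy}dimethylsilane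
Conditions: TBSCl, imidazole, DMF, rt
Reagents that add atoms: tert-butyldimethylsilyl chloride (TBSCl), CC(C)(C)[Si](C)(C)Cl
Why: Silylation of the primary alcohol masks it for the organometallic and oxidation steps with a group that fluoride later removes without exposing the benzylic C–O bonds to long hydrogenolysis.

**Step 6**
Reactants: 9 tert-butyl{[(2S,3R,4S)-2-[4-(benzyloxy)-3-methoxyphenyl]-4-vinyloxolan-3-yl]methoxy}dimethylsilane
Product: 10 (2S,3R,4S)-2-[4-(benzyloxy)-3-methoxyphenyl]-3-[(tert-butyldimethylsilyloxy)methyl]oxolane-4-carbaldehyde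
Conditions: OsO4 (2 mol %), NaIO4 (4 equiv), 2,6-lutidine (2 equiv), dioxane–H2O (3:1), rt
Reagents that add atoms: osmium tetroxide, O=[Os](=O)(=O)=O; sodium periodate, [Na+].[O-]I(=O)(=O)=O
Why: Lemieux–Johnson oxidation (catalytic dihydroxylation, then periodate glycol cleavage) converts the terminal alkene to the aldehyde and is preferred to ozone because it spares the electron-rich arenes and the benzyl ether, the lutidine buffer keeping C4 in its already stable trans arrangement.

**Step 7**
Reactants: 10 (2S,3R,4S)-2-[4-(benzyloxy)-3-methoxyphenyl]-3-[(tert-butyldimethylsilyloxy)methyl]oxolane-4-carbaldehyde; 11 4-bromo-1,2-bis(benzyloxy)benzene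
Product: 13 [3,4-bis(benzyloxy)phenyl]{(2S,3R,4S)-2-[4-(benzyloxy)-3-methoxyphenyl]-3-[(tert-butyldimethylsilyloxy)methyl]oxolan-4-yl}methanol as a mixture of C7' epimers, via aryl Grignard reagent 12 (not isolated)
Conditions: 11, Mg, THF, 40 °C (I2 initiation); then 10, THF, −78 °C; aq NH4Cl
Reagents that add atoms: none
Why: Grignard formation and 1,2-addition to the aldehyde form the C4–C7' bond; the aryl group is expected to enter the carbonyl face remote from C3 and so favour the unwanted C7' epimer, which is why both epimers are taken on to the ketone.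

**Step 8**
Reactants: 13 [3,4-bis(benzyloxy)phenyl]{(2S,3R,4S)-2-[4-(benzyloxy)-3-methoxyphenyl]-3-[(tert-butyldimethylsilyloxy)methyl]oxolan-4-yl}methanol (C7' epimers)
Product: 14 [3,4-bis(benzyloxy)phenyl]{(2S,3R,4S)-2-[4-(benzyloxy)-3-methoxyphenyl]-3-[(tert-butyldimethylsilyloxy)methyl]oxolan-4-yl}methanone
Conditions: Dess–Martin periodinane, CH2Cl2, 0 °C to rt
Reagents that add atoms: none
Why: Dess–Martin oxidation converges both carbinol epimers on one aryl ketone under nearly neutral conditions that spare the silyl and benzyl ethers, with the alpha centre C4 remaining trans to C3.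

**Step 9**
Reactants: 14 [3,4-bis(benzyloxy)phenyl]{(2S,3R,4S)-2-[4-(benzyloxy)-3-methoxyphenyl]-3-[(tert-butyldimethylsilyloxy)methyl]oxolan-4-yl}methanone
Product: 15 (R)-[3,4-bis(benzyloxy)phenyl]{(2S,3R,4S)-2-[4-(benzyloxy)-3-methoxyphenyl]-3-[(tert-butyldimethylsilyloxy)methyl]oxolan-4-yl}methanol
Conditions: Zn(BH4)2, Et2O, −20 °C
Reagents that add atoms: none
Why: Chelation-controlled hydride reduction in which zinc bridges the ketone oxygen and ring oxygen O1 (six-membered chelate through C4–C5) and hydride enters on the carbonyl face remote from C3 and its CH2OTBS arm, the same face that the Felkin–Anh arrangement with C3 as the large group exposes, giving the (R)-carbinol, the epimer complementary to that from the Grignard addition.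

**Step 10**
Reactants: 15 (R)-[3,4-bis(benzyloxy)phenyl]{(2S,3R,4S)-2-[4-(benzyloxy)-3-methoxyphenyl]-3-[(tert-butyldimethylsilyloxy)methyl]oxolan-4-yl}methanol
Product: 16 (R)-[3,4-bis(benzyloxy)phenyl]{(2S,3R,4S)-2-[4-(benzyloxy)-3-methoxyphenyl]-3-(hydroxymethyl)oxolan-4-yl}methanol
Conditions: TBAF, THF, rt
Reagents that add atoms: none
Why: Fluoride-induced cleavage of the Si–O bond frees the primary alcohol under conditions to which the benzylic alcohol, the benzylic ring ether and the aryl benzyl ethers are inert.

**Step 11**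
Reactants: 16 (R)-[3,4-bis(benzyloxy)phenyl]{(2S,3R,4S)-2-[4-(benzyloxy)-3-methoxyphenyl]-3-(hydroxymethyl)oxolan-4-yl}methanol
Product: 17 (2S,3R,4S)-4-[(R)-(3,4-dihydroxyphenyl)(hydroxy)methyl]-2-(4-hydroxy-3-methoxyphenyl)-3-(hydroxymethyl)oxolane (target)
Conditions: H2 (1 atm), 10% Pd/C, EtOAc–MeOH, rt
Reagents that add atoms: none
Why: Catalytic hydrogenolysis of the three aryl benzyl ethers, the fastest-cleaving class of benzyl ethers, under neutral conditions and stopped at full conversion so that the benzylic C7'–OH and C2–O1 bonds stay intact; no stereocentre is affected.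

**Compound list**

1 | 4-(benzyloxy)-3-methoxybenzaldehyde (O-benzylvanillin) | COc1cc(C=O)ccc1OCc1ccccc1 | starting material
2 | dimethyl malonate | COC(=O)CC(=O)OC | starting material
3 | dimethyl 2-[4-(benzyloxy)-3-methoxybenzylidene]malonate | COC(=O)C(=Cc1ccc(OCc2ccccc2)c(OC)c1)C(=O)OC | intermediate
4 | 2-vinyloxirane (racemic) | C=CC1CO1 | starting material
5 | dimethyl (2R,4S)-2-[4-(benzyloxy)-3-methoxyphenyl]-4-vinyloxolane-3,3-dicarboxylate (2,4-cis) | COc1cc([C@H]2OC[C@@H](C=C)C2(C(=O)OC)C(=O)OC)ccc1OCc1ccccc1 | intermediate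
6 | methyl (2S,4S)-2-[4-(benzyloxy)-3-methoxyphenyl]-4-vinyloxolane-3-carboxylate, mixture of C3 epimers | COc1cc([C@H]2OC[C@@H](C=C)C2C(=O)OC)ccc1OCc1ccccc1 | intermediate (not isolated)
7 | methyl (2S,3S,4S)-2-[4-(benzyloxy)-3-methoxyphenyl]-4-vinyloxolane-3-carboxylate (all-trans) | COc1cc([C@H]2OC[C@@H](C=C)[C@@H]2C(=O)OC)ccc1OCc1ccccc1 | intermediate
8 | [(2S,3R,4S)-2-[4-(benzyloxy)-3-methoxyphenyl]-4-vinyloxolan-3-yl]methanol | COc1cc([C@H]2OC[C@@H](C=C)[C@@H]2CO)ccc1OCc1ccccc1 | intermediate
9 | tert-butyl{[(2S,3R,4S)-2-[4-(benzyloxy)-3-methoxyphenyl]-4-vinyloxolan-3-yl]methoxy}dimethylsilane | COc1cc([C@H]2OC[C@@H](C=C)[C@@H]2CO[Si](C)(C)C(C)(C)C)ccc1OCc1ccccc1 | intermediate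
10 | (2S,3R,4S)-2-[4-(benzyloxy)-3-methoxyphenyl]-3-[(tert-butyldimethylsilyloxy)methyl]oxolane-4-carbaldehyde | COc1cc([C@H]2OC[C@@H](C=O)[C@@H]2CO[Si](C)(C)C(C)(C)C)ccc1OCc1ccccc1 | intermediate
11 | 4-bromo-1,2-bis(benzyloxy)benzene | Brc1ccc(OCc2ccccc2)c(OCc2ccccc2)c1 | starting material
12 | [3,4-bis(benzyloxy)phenyl]magnesium bromide | Br[Mg]c1ccc(OCc2ccccc2)c(OCc2ccccc2)c1 | intermediate (not isolated)
13 | [3,4-bis(benzyloxy)phenyl]{(2S,3R,4S)-2-[4-(benzyloxy)-3-methoxyphenyl]-3-[(tert-butyldimethylsilyloxy)methyl]oxolan-4-yl}methanol, C7' epimer mixture | COc1cc([C@H]2OC[C@@H](C(O)c3ccc(OCc4ccccc4)c(OCc4ccccc4)c3)[C@@H]2CO[Si](C)(C)C(C)(C)C)ccc1OCc1ccccc1 | intermediate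
14 | [3,4-bis(benzyloxy)phenyl]{(2S,3R,4S)-2-[4-(benzyloxy)-3-methoxyphenyl]-3-[(tert-butyldimethylsilyloxy)methyl]oxolan-4-yl}methanone | COc1cc([C@H]2OC[C@@H](C(=O)c3ccc(OCc4ccccc4)c(OCc4ccccc4)c3)[C@@H]2CO[Si](C)(C)C(C)(C)C)ccc1OCc1ccccc1 | intermediate
15 | (R)-[3,4-bis(benzyloxy)phenyl]{(2S,3R,4S)-2-[4-(benzyloxy)-3-methoxyphenyl]-3-[(tert-butyldimethylsilyloxy)methyl]oxolan-4-yl}methanol | COc1cc([C@H]2OC[C@@H]([C@@H](O)c3ccc(OCc4ccccc4)c(OCc4ccccc4)c3)[C@@H]2CO[Si](C)(C)C(C)(C)C)ccc1OCc1ccccc1 | intermediate
16 | (R)-[3,4-bis(benzyloxy)phenyl]{(2S,3R,4S)-2-[4-(benzyloxy)-3-methoxyphenyl]-3-(hydroxymethyl)oxolan-4-yl}methanol | COc1cc([C@H]2OC[C@@H]([C@@H](O)c3ccc(OCc4ccccc4)c(OCc4ccccc4)c3)[C@@H]2CO)ccc1OCc1ccccc1 | intermediate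
17 | (2S,3R,4S)-4-[(R)-(3,4-dihydroxyphenyl)(hydroxy)methyl]-2-(4-hydroxy-3-methoxyphenyl)-3-(hydroxymethyl)oxolane | COc1cc([C@H]2OC[C@@H]([C@@H](O)c3ccc(O)c(O)c3)[C@@H]2CO)ccc1O | target

**Step count**

Total steps: 11. Longest linear sequence: 11 steps (1 to 17); the aryl Grignard reagent is made in the flask from commercial 11 within step 7.

**Steps most likely to fail**

Step 2 (key step). The chiral catalyst may discriminate poorly between the two faces of the allyl unit during ring closure. It may also turn over slowly with the electron-rich acceptor, so that the zwitterion decays by isomerisation and oligomerisation; either way 5 would be obtained in insufficient enantiomeric purity. The fallback separates ring construction from enantiocontrol and sets out again from 3 and 4. The annulation is run with achiral Pd(PPh3)4 in THF at 40 °C, the established racemic form of this cycloaddition, to give the racemic cis cycloadduct F1. The conditions of step 3 take F1 through the racemic C3-epimer mixture F2 to the racemic all-trans ester F3, and LiAlH4 as in step 4 gives the racemic alcohol F4. F4 is resolved by preparative chromatography on a chiral stationary phase (cellulose tris(3,5-dimethylphenylcarbamate)); its (2S,3R,4S) enantiomer is compound 8, where the route is rejoined.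

Step 3. At 150 °C the ester enolate released on decarboxylation may expel O1 by β-elimination, opening ring A across C2–C3 and eroding the C2 configuration, and chloride may attack the hindered diester only sluggishly. The fallback sets out from 5 and avoids a free enolate at high temperature. Mono-saponification (KOH, 1.1 equiv, MeOH–H2O, 40 °C) gives the malonic half-acid F5, which loses CO2 as the neutral acid on heating in toluene at 110 °C. This gives the C3-epimer mixture 6, where the route is rejoined; equilibration with NaOMe as in step 3 then gives 7.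

Step 9. Hydride delivery may show poor facial selectivity if chelated and open transition states compete, giving a mixture of C7' epimers. The fallback sets out from 14 and replaces substrate control by reagent control. A Corey–Bakshi–Shibata reduction (catalytic 2-methyl-CBS-oxazaborolidine of the required handedness, BH3·SMe2, THF, −20 °C), with the aryl group acting as the large substituent, should give the (R)-carbinol 15 directly, where the route is rejoined; no new compound is made (F0).

**Further compounds**

F1 | step 2 | racemic dimethyl cis-2-[4-(benzyloxy)-3-methoxyphenyl]-4-vinyloxolane-3,3-dicarboxylate (5 plus its enantiomer) | COc1cc([C@H]2OC[C@@H](C=C)C2(C(=O)OC)C(=O)OC)ccc1OCc1ccccc1.COc1cc([C@@H]2OC[C@H](C=C)C2(C(=O)OC)C(=O)OC)ccc1OCc1ccccc1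
F2 | step 2 | racemic methyl 2,4-cis-2-[4-(benzyloxy)-3-methoxyphenyl]-4-vinyloxolane-3-carboxylate, C3 epimer mixture | COc1cc([C@H]2OC[C@@H](C=C)C2C(=O)OC)ccc1OCc1ccccc1.COc1cc([C@@H]2OC[C@H](C=C)C2C(=O)OC)ccc1OCc1ccccc1
F3 | step 2 | racemic all-trans methyl 2-[4-(benzyloxy)-3-methoxyphenyl]-4-vinyloxolane-3-carboxylate (7 plus its enantiomer) | COc1cc([C@H]2OC[C@@H](C=C)[C@@H]2C(=O)OC)ccc1OCc1ccccc1.COc1cc([C@@H]2OC[C@H](C=C)[C@H]2C(=O)OC)ccc1OCc1ccccc1
F4 | step 2 | racemic all-trans [2-[4-(benzyloxy)-3-methoxyphenyl]-4-vinyloxolan-3-yl]methanol (8 plus its enantiomer) | COc1cc([C@H]2OC[C@@H](C=C)[C@@H]2CO)ccc1OCc1ccccc1.COc1cc([C@@H]2OC[C@H](C=C)[C@H]2CO)ccc1OCc1ccccc1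
F5 | step 3 | (2R,4S)-2-[4-(benzyloxy)-3-methoxyphenyl]-3-(methoxycarbonyl)-4-vinyloxolane-3-carboxylic acid (C3 configuration not defined) | COc1cc([C@H]2OC[C@@H](C=C)C2(C(=O)O)C(=O)OC)ccc1OCc1ccccc1
F0 | step 9 | none | none
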